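**Retrosynthetic overview**

1. Numbering used here: cyclohexene C1 (stereocentre) – C2(CH3)=C3 – C4 – C5 – C6(CH3)2; side chain C1′ to C9′ counted from C1. The target is (S) at C1.
2. The last C–C bond made is C2′–C3′, by Negishi coupling of a ring-bearing primary iodide with an (E,E)-iodo-dienyl diacetate built from but-2-yne-1,4-diol (anti-carbomagnesiation, then hydrozirconation–iodination).
3. Ring: the triad C5–C6(CH3)2–C1 is the α′-carbon, C4 and β-carbon of 4,4-dimethylcyclopent-2-enone. A (Z)-but-2-ene-1,3-diyl unit (C4–C3=C2) is stitched across it in one palladium-catalysed operation: C4–C5 by enantioselective decarboxylative α′-allylation, C1–C2 by reductive Heck closure.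
4. Enabling feature: the quaternary gem-dimethyl carbon C6, flanked by C1 and C5 in the cyclohexene. It leaves the cyclopentenone a single enolisable site and makes C1 and C5 the bridgeheads of a cis-bridged bicyclo[3.2.1]octenone.
5. Ring order: the cyclohexene is the only ring of the target and closes in the key step, inside the temporary bicycle. The two-carbon bridge C1′–C2′ is then cut at C5–C2′ by alkoxy-radical β-scission with hydrogen-atom transfer, leaving C5H2 and C2′ as an ester.

Key step: step 4

Assumption: one enantiomer of t-BuPHOX gives the (5S) sense of α′-allylation that the route needs; which one is to be established on the first run.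

**Step 1**
Reactants: 1 but-2-yn-1-ol
Product: 3 (2Z)-3-bromobut-2-en-1-ol, via alkenylalanate 2 (not isolated)
Conditions: NaAlH2(OCH2CH2OMe)2, THF, 0 to 25 °C; then NBS, −78 to 0 °C
Reagents that add atoms: N-bromosuccinimide, O=C1CCC(=O)N1Br
Why: alkoxide-directed trans-hydroalumination should put aluminium on C3 cis to the CH2O group in the cyclic alanate 2, and bromodealumination with retention then fixes the Z alkenyl bromide (hydroalumination–halogenation of a propargylic alcohol).

**Step 2**
Reactants: 3 (2Z)-3-bromobut-2-en-1-ol
Product: 4 (2Z)-3-bromobut-2-en-1-yl 1H-imidazole-1-carboxylate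
Conditions: 1,1′-carbonyldiimidazole, CH2Cl2, 0 to 25 °C
Reagents that add atoms: 1,1′-carbonyldiimidazole, O=C(n1ccnc1)n1ccnc1
Why: the primary allylic alcohol should displace one imidazole of the reagent to give a stable alkoxycarbonyl donor (acyl transfer).

**Step 3**
Reactants: 5 4,4-dimethylcyclopent-2-en-1-one; 4 (2Z)-3-bromobut-2-en-1-yl 1H-imidazole-1-carboxylate
Product: 7 (2Z)-3-bromobut-2-en-1-yl 3,3-dimethylcyclopenta-1,4-dien-1-yl carbonate, via sodium dienolate 6 (not isolated)
Conditions: NaN(SiMe3)2, THF, −78 °C; then 4, BF3·OEt2, −78 °C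
Reagents that add atoms: none
Why: C4 of 5 is quaternary, so the base can only remove an α′ proton, and the single cross-conjugated dienolate 6 should be O-acylated by the BF3-activated imidazolide (enol carbonate formation).

**Step 4**
Reactants: 7 (2Z)-3-bromobut-2-en-1-yl 3,3-dimethylcyclopenta-1,4-dien-1-yl carbonate
Product: 9 (1R,5S)-2,8,8-trimethylbicyclo[3.2.1]oct-2-en-6-one, via allylated enone 8 (not isolated)
Conditions: Pd2(dba)3 (2.5 mol %), t-BuPHOX (6 mol %, the enantiomer that gives (5S)-8), 1,4-dioxane, 25 °C; then HCO2Na, n-Bu4NCl, DMF, 80 °C (same flask)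
Reagents that add atoms: none
Why: Proposed new method: one zerovalent palladium/PHOX catalyst is asked to run two known cycles in sequence (auto-tandem catalysis): at 25 °C it ionises the allyl enol carbonate, CO2 is lost and the palladium-bound dienolate is C-allylated at the α′ carbon to give 8 (C4–C5; closest known type: decarboxylative asymmetric Tsuji–Trost allylation of allyl enol carbonates), and at 80 °C the released catalyst inserts into the alkenyl C–Br bond, the alkenylpalladium adds across the enone with carbon delivery to the β-carbon (C1–C2) and formate reduces the palladium enolate (closest known type: reductive Mizoroki–Heck cyclisation of alkenyl halides onto enones). The only ring closed is the cyclohexene C1–C6, by 6-exo-trig carbopalladation, which leaves it inside a cis-bridged bicyclo[3.2.1]octenone. The temporary stereocentre C5 is set by the chiral ligand, which selects one face of the planar dienolate in the allylation, and C1 is set by the substrate, because the three-carbon tether on C5 can reach the β-carbon only on its own face, so C1 is relayed from C5 and then locked as a bridgehead. The step needs ionisation of the carbonate before C–Br insertion (secured by the temperature gap), attack at the unsubstituted allyl terminus (the other terminus carries Br and CH3), a single enolisation site (C4 of the enone is quaternary) and Br cis to the CH2 group (fixed in 3 and also the preferred allyl geometry, with methyl syn), without which the six-membered ring cannot close. The alkene arrives regiodefined at C2=C3 and cannot move to C1=C2, which would be a bridgehead double bond.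

**Step 5**
Reactants: 9 (1R,5S)-2,8,8-trimethylbicyclo[3.2.1]oct-2-en-6-one
Product: 11 methyl 2-[(1S)-2,6,6-trimethylcyclohex-2-en-1-yl]acetate, via methoxy hydroperoxide 10 (not isolated)
Conditions: H2O2 (50 % aq., 1.2 equiv), HC(OMe)3, TsOH·H2O (cat.), MeOH, 0 to 25 °C; then FeSO4·7H2O, PhSH, MeOH, 0 to 25 °C
Reagents that add atoms: methanol, CO; hydrogen peroxide, OO
Why: acid-catalysed perketal formation gives 10, divalent iron cleaves its O–O bond, the alkoxy radical undergoes β-scission toward the more substituted bridgehead carbon (the temporary bond to C5, with relief of bicyclic strain) and the thiol caps the ring radical by hydrogen-atom transfer, so C5 becomes CH2 and C1 is not touched (reductive alkoxy-radical fragmentation of an α-alkoxy hydroperoxide).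

**Step 6**
Reactants: 11 methyl 2-[(1S)-2,6,6-trimethylcyclohex-2-en-1-yl]acetate
Product: 12 2-[(1S)-2,6,6-trimethylcyclohex-2-en-1-yl]ethan-1-ol
Conditions: LiAlH4, Et2O, 0 °C
Reagents that add atoms: none
Why: hydride reduction of the ester should give the primary alcohol without affecting the isolated alkene or the non-enolisable stereocentre.

**Step 7**
Reactants: 12 2-[(1S)-2,6,6-trimethylcyclohex-2-en-1-yl]ethan-1-ol
Product: 13 (6S)-6-(2-iodoethyl)-1,5,5-trimethylcyclohex-1-ene
Conditions: I2, PPh3, imidazole, CH2Cl2, 0 to 25 °C
Reagents that add atoms: iodine, [I][I]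
Why: the primary alcohol should be converted into the iodide by SN2 displacement remote from the stereocentre (Appel-type iodination).

**Step 8**
Reactants: 14 pent-3-yn-1-ol
Product: 15 5-bromopent-2-yne
Conditions: CBr4, PPh3, CH2Cl2, 0 °C
Reagents that add atoms: carbon tetrabromide, BrC(Br)(Br)Br
Why: Appel bromination converts the primary homopropargylic alcohol into the bromide under neutral conditions.

**Step 9**
Reactants: 15 5-bromopent-2-yne; 16 but-2-yne-1,4-diol
Product: 18 (2E)-2-(pent-3-yn-1-yl)but-2-ene-1,4-diol, via Grignard reagent 17 (not isolated)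
Conditions: Mg, THF, 25 to 40 °C (15 to 17, 3.3 equiv); then 16, CuI (10 mol %), THF, 0 °C to reflux; aq. NH4Cl
Reagents that add atoms: none
Why: the magnesium alkoxide of the propargylic diol directs a copper-catalysed anti-carbomagnesiation through a five-membered oxamagnesacycle, so the alkyl group and the hydrogen end up trans and the E 2-alkylbut-2-ene-1,4-diol should result, the symmetric alkyne leaving no regiochemical choice.

**Step 10**
Reactants: 18 (2E)-2-(pent-3-yn-1-yl)but-2-ene-1,4-diol
Product: 20 (2E)-2-[(3E)-4-iodopent-3-en-1-yl]but-2-ene-1,4-diol, via alkenylzirconocene 19 (not isolated)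
Conditions: Cp2Zr(H)Cl (3.3 equiv), THF, 25 to 40 °C; then I2, 0 °C
Reagents that add atoms: iodine, [I][I]
Why: the hydroxyls are first capped as zirconium alkoxides, then syn-hydrozirconation of the methyl-capped alkyne, equilibrated by the excess reagent, should place zirconium on the methyl-bearing carbon and iodinolysis with retention gives the E alkenyl iodide (hydrozirconation–iodination).

**Step 11**
Reactants: 20 (2E)-2-[(3E)-4-iodopent-3-en-1-yl]but-2-ene-1,4-diol
Product: 21 (2E)-2-[(3E)-4-iodopent-3-en-1-yl]but-2-ene-1,4-diyl diacetate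
Conditions: Ac2O, pyridine, DMAP (cat.), CH2Cl2, 0 to 25 °C
Reagents that add atoms: acetic anhydride, CC(=O)OC(C)=O
Why: DMAP-catalysed acylation should esterify both primary allylic hydroxyls.

**Step 12**
Reactants: 13 (6S)-6-(2-iodoethyl)-1,5,5-trimethylcyclohex-1-ene; 21 (2E)-2-[(3E)-4-iodopent-3-en-1-yl]but-2-ene-1,4-diyl diacetate
Product: 23 (2E)-2-{(3E)-4-methyl-6-[(1S)-2,6,6-trimethylcyclohex-2-en-1-yl]hex-3-en-1-yl}but-2-ene-1,4-diyl diacetate, via alkylzinc iodide 22 (not isolated)
Conditions: Zn dust, LiCl, THF, 25 to 40 °C (13 to 22); then 21, Pd(dppf)Cl2 (5 mol %), THF, 25 to 40 °C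
Reagents that add atoms: none
Why: zinc insertion into the primary C–I bond gives an alkylzinc that should couple with the alkenyl iodide with retention of the E geometry, oxidative addition to the alkenyl iodide being much faster than ionisation of the allylic acetates (Negishi sp3–sp2 coupling).

**Compound list**

1 | but-2-yn-1-ol | CC#CCO | starting material
2 | sodium alkenylalanate (five-membered O–Al–C chelate, Al on C3 cis to the CH2O group) | CC1=CCO[Al-]1(OCCOC)OCCOC.[Na+] | intermediate
3 | (2Z)-3-bromobut-2-en-1-ol | C/C(Br)=C/CO | intermediate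
4 | (2Z)-3-bromobut-2-en-1-yl 1H-imidazole-1-carboxylate | C/C(Br)=C/COC(=O)n1ccnc1 | intermediate
5 | 4,4-dimethylcyclopent-2-en-1-one | O=C1C=CC(C)(C)C1 | starting material
6 | sodium 3,3-dimethylcyclopenta-1,4-dien-1-olate | [Na+].[O-]C1=CC(C)(C)C=C1 | intermediate
7 | (2Z)-3-bromobut-2-en-1-yl 3,3-dimethylcyclopenta-1,4-dien-1-yl carbonate | C/C(Br)=C/COC(=O)OC1=CC(C)(C)C=C1 | intermediate
8 | (5S)-5-[(2Z)-3-bromobut-2-en-1-yl]-4,4-dimethylcyclopent-2-en-1-one | O=C1C=CC(C)(C)[C@@H]1C/C=C(/C)Br | intermediate
9 | (1R,5S)-2,8,8-trimethylbicyclo[3.2.1]oct-2-en-6-one | O=C1C[C@@H]2C(C)=CC[C@H]1C2(C)C | intermediate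
10 | (1R,5S)-6-hydroperoxy-6-methoxy-2,8,8-trimethylbicyclo[3.2.1]oct-2-ene (either configuration at C6) | COC1(OO)C[C@@H]2C(C)=CC[C@H]1C2(C)C | intermediate
11 | methyl 2-[(1S)-2,6,6-trimethylcyclohex-2-en-1-yl]acetate | COC(=O)C[C@@H]1C(C)=CCCC1(C)C | intermediate
12 | 2-[(1S)-2,6,6-trimethylcyclohex-2-en-1-yl]ethan-1-ol | OCC[C@@H]1C(C)=CCCC1(C)C | intermediate
13 | (6S)-6-(2-iodoethyl)-1,5,5-trimethylcyclohex-1-ene | ICC[C@@H]1C(C)=CCCC1(C)C | intermediate
14 | pent-3-yn-1-ol | CC#CCCO | starting material
15 | 5-bromopent-2-yne | CC#CCCBr | intermediate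
16 | but-2-yne-1,4-diol | OCC#CCO | starting material
17 | pent-3-yn-1-ylmagnesium bromide | CC#CCC[Mg]Br | intermediate
18 | (2E)-2-(pent-3-yn-1-yl)but-2-ene-1,4-diol | CC#CCC/C(CO)=C\CO | intermediate
19 | alkenylzirconocene chloride (Zr on the methyl-bearing alkenyl carbon, trans to the chain; both hydroxyls as Cp2Zr(Cl) alkoxides) | C/C(=C\CC/C(CO[Zr](Cl)(C1C=CC=C1)C1C=CC=C1)=C\CO[Zr](Cl)(C1C=CC=C1)C1C=CC=C1)[Zr](Cl)(C1C=CC=C1)C1C=CC=C1 | intermediate
20 | (2E)-2-[(3E)-4-iodopent-3-en-1-yl]but-2-ene-1,4-diol | C/C(I)=C\CC/C(CO)=C\CO | intermediate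
21 | (2E)-2-[(3E)-4-iodopent-3-en-1-yl]but-2-ene-1,4-diyl diacetate | C/C(I)=C\CC/C(COC(C)=O)=C\COC(C)=O | intermediate
22 | {2-[(1S)-2,6,6-trimethylcyclohex-2-en-1-yl]ethyl}zinc iodide | I[Zn]CC[C@@H]1C(C)=CCCC1(C)C | intermediate
23 | (2E)-2-{(3E)-4-methyl-6-[(1S)-2,6,6-trimethylcyclohex-2-en-1-yl]hex-3-en-1-yl}but-2-ene-1,4-diyl diacetate | CC(=O)OC/C=C(\CC/C=C(\C)CC[C@@H]1C(C)=CCCC1(C)C)COC(C)=O | target

**Step count**

Total: 12 steps. Longest linear sequence: 8 steps (steps 1 to 7, then 12).

**Steps most likely to fail**

Step 4 (Proposed new method). The second palladium cycle may not start (slow insertion into the alkenyl C–Br bond with the PHOX ligand), reductive loss of bromine may outrun carbopalladation, or the α′ centre may lose enantiopurity at 80 °C before ring closure. The fallback sets out from 7 and comes back at 9. The allylation is run alone (Pd2(dba)3, t-BuPHOX, dioxane, 25 °C) and 8 is isolated. The second bond is then closed without palladium, by a tin hydride mediated 6-exo alkenyl-radical cyclisation onto the enone (Bu3SnH, AIBN, benzene, 80 °C), a known radical conjugate addition that gives the same cis-bridged ketone. No compound outside the list is made (F0).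

Step 5. Free peroxide may give hydroxyl-radical damage at the ring alkene, the hindered ketone may not form the perketal completely, or β-scission may go toward the primary carbon. The fallback sets out from 9 and comes back at 12. NaBH4 in MeOH gives the bicyclic alcohol (1R,5S)-2,8,8-trimethylbicyclo[3.2.1]oct-2-en-6-ol F1. PhI(OAc)2 and I2 under visible light form the hypoiodite, whose alkoxy radical fragments to the iodo aldehyde 2-[(1R)-5-iodo-2,6,6-trimethylcyclohex-2-en-1-yl]acetaldehyde F2. Bu3SnH with AIBN removes the iodine to give 2-[(1S)-2,6,6-trimethylcyclohex-2-en-1-yl]acetaldehyde F3, and NaBH4 then gives 12.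

Step 9. Carbomagnesiation of the alkoxide by a primary alkyl Grignard reagent may be slow, so that protonation and homocoupling of 17 take over. The fallback sets out from 16 and comes back at 18. Trans-hydroalumination and iodination of 16 (NaAlH2(OCH2CH2OMe)2, THF; then I2) give (2Z)-2-iodobut-2-ene-1,4-diol F4. Zinc insertion into 15 gives pent-3-yn-1-ylzinc bromide F5, which is coupled with F4 under Negishi conditions (Pd(dppf)Cl2, THF, excess F5 to cover the two hydroxyls) with retention of the alkene geometry to give 18.

**Further compounds**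

F0 | step 4 | none | none
F1 | step 5 | (1R,5S)-2,8,8-trimethylbicyclo[3.2.1]oct-2-en-6-ol (either configuration at C6) | OC1C[C@@H]2C(C)=CC[C@H]1C2(C)C
F2 | step 5 | 2-[(1R)-5-iodo-2,6,6-trimethylcyclohex-2-en-1-yl]acetaldehyde (either configuration at C5) | O=CC[C@@H]1C(C)=CCC(I)C1(C)C
F3 | step 5 | 2-[(1S)-2,6,6-trimethylcyclohex-2-en-1-yl]acetaldehyde | O=CC[C@@H]1C(C)=CCCC1(C)C
F4 | step 9 | (2Z)-2-iodobut-2-ene-1,4-diol | OC/C=C(\I)CO
F5 | step 9 | pent-3-yn-1-ylzinc bromide | CC#CCC[Zn]Br
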